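**Plan**

- The target is a 4‑methoxycyclohex‑2‑enone (ring numbered C1 = ketone, C2=C3, C4 = CH–OMe, C5 = CH2, C6 = quaternary). The ring ketone C1 and the side‑chain aryl ketone are 1,4‑related through C6, so C6 is the β‑carbon of the aryl ketone and C1 can arrive as an acyl‑anion equivalent.
- Retrosynthesis: remove the C2=C3 unsaturation, then cut C1–C6, which opens the only carbocycle to an aldehyde tethered to a (Z)‑tetrasubstituted aryl enone. That chain is cut at aryl–CO (Grignard on a Weinreb amide), at O–CH3, at C6–allyl (Stille coupling of an enol triflate), and at the propanoate, acetoacetate and prenyl C–C bonds.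
- Forward: the chain is joined linearly. A temporary δ‑lactone ring fixes the geometry of the tetrasubstituted alkene and is opened again. A prenyl alkene serves as masked aldehyde. The cyclohexanone is closed by a carbene‑catalysed intramolecular Stetter reaction and then dehydrogenated.
- Stereochemistry: C4 (OMe) comes from a Noyori hydrogenation. The quaternary C6 comes from the ring closure (chair with equatorial OMe, reinforced by the chiral carbene). The side‑chain methyl centre comes from syn delivery of acyl and H across the (Z)‑alkene in the same step.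

Key step: step 12

Assumption: the sense of induction of the aminoindanol‑derived triazolylidene on this acceptor class can be established on the first run; the route is written for the enantiomer matched with the substrate's own chair preference.

**Step 1**
Reactants: 1 methyl acetoacetate; 2 prenyl bromide (1‑bromo‑3‑methylbut‑2‑ene)
Product: 4 methyl 7‑methyl‑3‑oxooct‑6‑enoate, via acetoacetate dianion 3 (not isolated)
Conditions: NaH, THF, 0 °C; n‑BuLi, 0 °C; then 2, 0 °C to rt; aq. NH4Cl
Reagents that add atoms: none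
Why: γ‑alkylation of an acetoacetate dianion, in which the more basic terminal carbanion of 3 displaces the allylic bromide (SN2) and the stabilised α‑position stays untouched; no stereocentre is formed.

**Step 2**
Reactants: 4 methyl 7‑methyl‑3‑oxooct‑6‑enoate
Product: 5 methyl (3S)‑3‑hydroxy‑7‑methyloct‑6‑enoate
Conditions: H2 (4 atm), RuCl2[(S)‑BINAP] (0.5 mol %), MeOH, 80 °C
Reagents that add atoms: none
Why: Noyori asymmetric hydrogenation of a β‑keto ester, in which the chelated keto ester takes hydride on one face from the (S)‑BINAP ruthenium complex to give the (3S)‑alcohol (the future C4–O centre), while the remote trisubstituted alkene should not be reduced under these conditions.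

**Step 3**
Reactants: 5 methyl (3S)‑3‑hydroxy‑7‑methyloct‑6‑enoate; 6 tert‑butyl propanoate
Product: 8 tert‑butyl (5S)‑5‑hydroxy‑2,9‑dimethyl‑3‑oxodec‑8‑enoate (C2 epimers), via lithium ester enolate 7 (not isolated)
Conditions: LDA (3.3 equiv), 6 (3.3 equiv), THF, −78 °C; then 5, −78 to −30 °C; aq. NH4Cl
Reagents that add atoms: none
Why: crossed Claisen condensation of excess ester enolate with a free β‑hydroxy ester, in which the alkoxide formed first protects C5 from elimination and the product is held as its enolate; the new C2 centre is inconsequential because it becomes sp2 in the next steps.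

**Step 4**
Reactants: 8 tert‑butyl (5S)‑5‑hydroxy‑2,9‑dimethyl‑3‑oxodec‑8‑enoate
Product: 10 (6S)‑4‑hydroxy‑3‑methyl‑6‑(4‑methylpent‑3‑en‑1‑yl)‑5,6‑dihydro‑2H‑pyran‑2‑one, via acylketene 9 (not isolated)
Conditions: toluene, 110 °C
Reagents that add atoms: none
Why: thermal loss of tert‑butanol from the β‑keto tert‑butyl ester gives acylketene 9, which the δ‑hydroxyl traps to close the six‑membered lactone under neutral conditions that spare the prenyl alkene; no stereocentre is touched.

**Step 5**
Reactants: 10 (6S)‑4‑hydroxy‑3‑methyl‑6‑(4‑methylpent‑3‑en‑1‑yl)‑5,6‑dihydro‑2H‑pyran‑2‑one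
Product: 11 (2S)‑5‑methyl‑2‑(4‑methylpent‑3‑en‑1‑yl)‑6‑oxo‑3,6‑dihydro‑2H‑pyran‑4‑yl trifluoromethanesulfonate
Conditions: Tf2O, Et3N, CH2Cl2, −78 to 0 °C
Reagents that add atoms: trifluoromethanesulfonic anhydride, O=S(=O)(OS(=O)(=O)C(F)(F)F)C(F)(F)F
Why: O‑sulfonylation of the vinylogous acid gives a cyclic enol triflate in which the ring holds the C5 methylene and the lactone carbonyl on the same side of the C3=C4 bond, which fixes the later alkene geometry.

**Step 6**
Reactants: 11 enol triflate; 12 allyltributylstannane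
Product: 13 (6S)‑3‑methyl‑6‑(4‑methylpent‑3‑en‑1‑yl)‑4‑(prop‑2‑en‑1‑yl)‑5,6‑dihydro‑2H‑pyran‑2‑one
Conditions: Pd(PPh3)4 (5 mol %), LiCl, THF, 65 °C
Reagents that add atoms: none
Why: Stille coupling of an electron‑poor cyclic enol triflate with an allylstannane (oxidative addition, chloride‑assisted transmetalation, reductive elimination) places the allyl group on C4 with the ring geometry retained.

**Step 7**
Reactants: 13 allyl lactone
Product: 14 (2Z,5S)‑5‑hydroxy‑N‑methoxy‑N,2,9‑trimethyl‑3‑(prop‑2‑en‑1‑yl)deca‑2,8‑dienamide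
Conditions: Me(MeO)NH·HCl, AlMe3, CH2Cl2, 0 °C to rt; Rochelle salt work‑up; used at once
Reagents that add atoms: N,O‑dimethylhydroxylamine hydrochloride, CNOC.Cl
Why: Weinreb aminolysis of the lactone by the aluminium amide opens the temporary ring at the acyl C–O bond, so the tetrasubstituted alkene keeps the (Z) geometry (CH2 cis to carbonyl) and the carbinol centre is not touched.

**Step 8**
Reactants: 14 hydroxy Weinreb amide
Product: 15 (2Z,5S)‑N,5‑dimethoxy‑N,2,9‑trimethyl‑3‑(prop‑2‑en‑1‑yl)deca‑2,8‑dienamide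
Conditions: Me3OBF4, 1,8‑bis(dimethylamino)naphthalene, 4 Å MS, CH2Cl2, 0 °C to rt
Reagents that add atoms: trimethyloxonium tetrafluoroborate, C[O+](C)C.F[B-](F)(F)F
Why: O‑methylation with Meerwein's salt and a non‑nucleophilic base avoids a free alkoxide, which would relactonise onto the cis amide; the stereocentre is untouched because only the O–H bond reacts.

**Step 9**
Reactants: 15 methoxy Weinreb amide; 16 3,4‑dimethoxyphenylmagnesium bromide
Product: 17 (2Z,5S)‑1‑(3,4‑dimethoxyphenyl)‑5‑methoxy‑2,9‑dimethyl‑3‑(prop‑2‑en‑1‑yl)deca‑2,8‑dien‑1‑one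
Conditions: 16 (2.5 equiv), THF, 0 °C to rt; aq. NH4Cl
Reagents that add atoms: none
Why: aryl Grignard addition to a Weinreb amide stops at the chelated tetrahedral intermediate and gives the aryl ketone on work‑up; the fully substituted β‑carbon prevents conjugate addition.

**Step 10**
Reactants: 17 aryl enone
Product: 18 (2Z,5S)‑1‑(3,4‑dimethoxyphenyl)‑7‑(3,3‑dimethyloxiran‑2‑yl)‑5‑methoxy‑2‑methyl‑3‑(prop‑2‑en‑1‑yl)hept‑2‑en‑1‑one (both epoxide epimers)
Conditions: mCPBA (1.05 equiv), CH2Cl2, −10 to 0 °C
Reagents that add atoms: 3‑chloroperoxybenzoic acid, OOC(=O)c1cccc(Cl)c1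
Why: Prilezhaev epoxidation, in which the electron‑rich trisubstituted alkene should react far faster than the monosubstituted allyl alkene and the electron‑poor enone alkene; the epoxide configuration is irrelevant.

**Step 11**
Reactants: 18 epoxide
Product: 19 (4S,6Z)‑8‑(3,4‑dimethoxyphenyl)‑4‑methoxy‑7‑methyl‑8‑oxo‑6‑(prop‑2‑en‑1‑yl)oct‑6‑enal
Conditions: H5IO6, THF/H2O, 0 °C
Reagents that add atoms: none
Why: periodic acid opens the epoxide to the glycol and cleaves it (Malaprade‑type glycol cleavage) to the aldehyde and acetone, unmasking the acyl‑anion precursor without touching the allyl group.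

**Step 12**
Reactants: 19 aldehyde‑enone
Product: 20 (2R,4S)‑2‑[(2S)‑1‑(3,4‑dimethoxyphenyl)‑1‑oxopropan‑2‑yl]‑4‑methoxy‑2‑(prop‑2‑en‑1‑yl)cyclohexan‑1‑one
Conditions: the matched enantiomer of cis‑2‑(pentafluorophenyl)‑5a,10b‑dihydro‑4H,6H‑indeno[2,1‑b][1,2,4]triazolo[4,3‑d][1,4]oxazin‑2‑ium tetrafluoroborate (20 mol %), KHMDS (18 mol %), toluene, HMDS removed in vacuo; then 19, 0.02 M, 0 to 23 °C
Reagents that add atoms: none
Why: Proposed new method: the triazolylidene adds to the aldehyde of 19 and proton transfer gives the Breslow enaminol, whose nucleophilic former‑aldehyde carbon attacks the fully substituted β‑carbon of the (Z)‑aryl enone, after which the enolate is protonated and the carbene is expelled; the closest known reaction type is the asymmetric intramolecular Stetter reaction, established separately for β,β‑disubstituted acceptors (quaternary centres) and for α,β‑disubstituted acceptors (contiguous centres) but not for an α,β,β‑trisubstituted enone closed by an aliphatic aldehyde. The only ring formed is the cyclohexanone, closed 6‑exo‑trig. The quaternary centre (2R) should arise from attack on the alkene face that lets a chair‑like transition state keep the C4 methoxy group and the aroyl‑bearing alkene terminus equatorial and the allyl group axial, which places methoxy and ketone side chain cis, and the chiral carbene is chosen to reinforce this face. The side‑chain methyl centre (S) should arise from intramolecular transfer of the enaminol O–H proton to the enolate carbon on the face just attacked, a net syn addition of acyl and H across the alkene whose geometry (ring CH2 cis to aroyl, allyl cis to methyl) was fixed by the lactone ring of 13. The step needs the aldehyde to react at the hindered acceptor in preference to homo‑benzoin, aldol or base‑induced isomerisation of the skipped diene, which high dilution and a preformed carbene free of excess base should secure, and the aryl‑ketone conjugation makes the tetrasubstituted alkene the only Michael acceptor present.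

**Step 13**
Reactants: 20 cyclohexanone
Product: 23 (4R,6R)‑6‑[(2S)‑1‑(3,4‑dimethoxyphenyl)‑1‑oxopropan‑2‑yl]‑4‑methoxy‑6‑(prop‑2‑en‑1‑yl)cyclohex‑2‑en‑1‑one, via lithium enolate 21 (not isolated), via sulfilimine adduct 22 (not isolated)
Conditions: LiHMDS (1.1 equiv), THF, −78 °C; then N‑tert‑butylbenzenesulfinimidoyl chloride, −78 °C
Reagents that add atoms: none
Why: Mukaiyama dehydrogenation, in which kinetic deprotonation should occur at the only α‑CH2 of the ring ketone (its other α‑carbon is quaternary and the aryl ketone α‑H is tertiary and shielded by the quaternary carbon), the enolate is sulfenylated at carbon, and the adduct undergoes syn elimination at low temperature to the enone without touching the three stereocentres.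

**Compound list**

1 | methyl acetoacetate | CC(=O)CC(=O)OC | starting material
2 | prenyl bromide (1‑bromo‑3‑methylbut‑2‑ene) | CC(C)=CCBr | starting material
3 | sodium lithium dianion of methyl acetoacetate | [Li+].[Na+].C=C([O-])C=C([O-])OC | intermediate (not isolated)
4 | methyl 7‑methyl‑3‑oxooct‑6‑enoate | COC(=O)CC(=O)CCC=C(C)C | intermediate
5 | methyl (3S)‑3‑hydroxy‑7‑methyloct‑6‑enoate | COC(=O)C[C@@H](O)CCC=C(C)C | intermediate
6 | tert‑butyl propanoate | CCC(=O)OC(C)(C)C | starting material
7 | lithium enolate of tert‑butyl propanoate | [Li+].CC=C([O-])OC(C)(C)C | intermediate (not isolated)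
8 | tert‑butyl (5S)‑5‑hydroxy‑2,9‑dimethyl‑3‑oxodec‑8‑enoate | CC(C(=O)C[C@@H](O)CCC=C(C)C)C(=O)OC(C)(C)C | intermediate
9 | (5S)‑5‑hydroxy‑2,9‑dimethyl‑3‑oxodeca‑1,8‑dien‑1‑one (acylketene) | CC(=C=O)C(=O)C[C@@H](O)CCC=C(C)C | intermediate (not isolated)
10 | (6S)‑4‑hydroxy‑3‑methyl‑6‑(4‑methylpent‑3‑en‑1‑yl)‑5,6‑dihydro‑2H‑pyran‑2‑one | CC1=C(O)C[C@H](CCC=C(C)C)OC1=O | intermediate
11 | (2S)‑5‑methyl‑2‑(4‑methylpent‑3‑en‑1‑yl)‑6‑oxo‑3,6‑dihydro‑2H‑pyran‑4‑yl trifluoromethanesulfonate | CC1=C(OS(=O)(=O)C(F)(F)F)C[C@H](CCC=C(C)C)OC1=O | intermediate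
12 | allyltributylstannane | C=CC[Sn](CCCC)(CCCC)CCCC | starting material
13 | (6S)‑3‑methyl‑6‑(4‑methylpent‑3‑en‑1‑yl)‑4‑(prop‑2‑en‑1‑yl)‑5,6‑dihydro‑2H‑pyran‑2‑one | CC1=C(CC=C)C[C@H](CCC=C(C)C)OC1=O | intermediate
14 | (2Z,5S)‑5‑hydroxy‑N‑methoxy‑N,2,9‑trimethyl‑3‑(prop‑2‑en‑1‑yl)deca‑2,8‑dienamide | CON(C)C(=O)/C(C)=C(CC=C)\C[C@@H](O)CCC=C(C)C | intermediate
15 | (2Z,5S)‑N,5‑dimethoxy‑N,2,9‑trimethyl‑3‑(prop‑2‑en‑1‑yl)deca‑2,8‑dienamide | CON(C)C(=O)/C(C)=C(CC=C)\C[C@@H](OC)CCC=C(C)C | intermediate
16 | 3,4‑dimethoxyphenylmagnesium bromide | COc1ccc([Mg]Br)cc1OC | starting material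
17 | (2Z,5S)‑1‑(3,4‑dimethoxyphenyl)‑5‑methoxy‑2,9‑dimethyl‑3‑(prop‑2‑en‑1‑yl)deca‑2,8‑dien‑1‑one | COc1ccc(cc1OC)C(=O)/C(C)=C(CC=C)\C[C@@H](OC)CCC=C(C)C | intermediate
18 | (2Z,5S)‑1‑(3,4‑dimethoxyphenyl)‑7‑(3,3‑dimethyloxiran‑2‑yl)‑5‑methoxy‑2‑methyl‑3‑(prop‑2‑en‑1‑yl)hept‑2‑en‑1‑one | COc1ccc(cc1OC)C(=O)/C(C)=C(CC=C)\C[C@@H](OC)CCC1OC1(C)C | intermediate
19 | (4S,6Z)‑8‑(3,4‑dimethoxyphenyl)‑4‑methoxy‑7‑methyl‑8‑oxo‑6‑(prop‑2‑en‑1‑yl)oct‑6‑enal | COc1ccc(cc1OC)C(=O)/C(C)=C(CC=C)\C[C@@H](OC)CCC=O | intermediate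
20 | (2R,4S)‑2‑[(2S)‑1‑(3,4‑dimethoxyphenyl)‑1‑oxopropan‑2‑yl]‑4‑methoxy‑2‑(prop‑2‑en‑1‑yl)cyclohexan‑1‑one | C=CC[C@]1([C@H](C)C(=O)c2ccc(OC)c(OC)c2)C[C@@H](OC)CCC1=O | intermediate
21 | lithium enolate of 20 (ring C1–C6 enolate) | C=CC[C@]1([C@H](C)C(=O)c2ccc(OC)c(OC)c2)C[C@@H](OC)CC=C1[O-].[Li+] | intermediate (not isolated)
22 | 6‑(N‑tert‑butyl‑S‑phenylsulfinimidoyl) derivative of 20 | C=CC[C@]1([C@H](C)C(=O)c2ccc(OC)c(OC)c2)C[C@@H](OC)CC(S(=NC(C)(C)C)c2ccccc2)C1=O | intermediate (not isolated)
23 | (4R,6R)‑6‑[(2S)‑1‑(3,4‑dimethoxyphenyl)‑1‑oxopropan‑2‑yl]‑4‑methoxy‑6‑(prop‑2‑en‑1‑yl)cyclohex‑2‑en‑1‑one | C=CC[C@]1([C@H](C)C(=O)c2ccc(OC)c(OC)c2)C[C@@H](OC)C=CC1=O | target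

**Totals**

Total step count: 13. Longest linear sequence: 13 steps (from methyl acetoacetate).

**Steps most likely to fail**

1. Step 12 (Proposed new method). The hindered, twisted tetrasubstituted enone may be too poor an acceptor for the Breslow intermediate, so that aldehyde self‑condensation or base‑induced isomerisation of the skipped diene takes over. Fallback with known chemistry, replacing polar by radical acyl transfer: setting out from 19, Pinnick oxidation (NaClO2, NaH2PO4, 2‑methylbut‑2‑ene, t‑BuOH/H2O) would give (4S,6Z)‑8‑(3,4‑dimethoxyphenyl)‑4‑methoxy‑7‑methyl‑8‑oxo‑6‑(prop‑2‑en‑1‑yl)oct‑6‑enoic acid F1, and (PhSe)2/PBu3 would convert it into the Se‑phenyl selenoester F2. Bu3SnH/AIBN in benzene at 80 °C under high dilution would generate the acyl radical, whose polarity‑matched 6‑exo‑trig addition to the same β‑carbon and hydrogen transfer to the resulting α‑keto radical would return to the route at 20. The quaternary centre would then rest on the chair preference alone (equatorial methoxy) and the methyl centre on A1,3‑controlled hydrogen transfer, with base equilibration and chromatography to correct it if needed.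

2. Step 8. O‑methylation may lose out to relactonisation of the (Z)‑δ‑hydroxy amide with expulsion of the amine, or to O‑alkylation of the amide. Fallback, methylating at the carboxylate stage where ring closure is impossible: setting out from 13, KOH in THF/H2O would give potassium (2Z,5S)‑5‑hydroxy‑2,9‑dimethyl‑3‑(prop‑2‑en‑1‑yl)deca‑2,8‑dienoate F3. NaH (limited to the alkoxide) and excess MeI in DMF would methylate both oxygens to methyl (2Z,5S)‑5‑methoxy‑2,9‑dimethyl‑3‑(prop‑2‑en‑1‑yl)deca‑2,8‑dienoate F4. Me(MeO)NH·HCl/i‑PrMgCl in THF at −20 °C would convert the ester into the Weinreb amide, returning to the route at 15.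

3. Step 13. Regiocontrol in the deprotonation may be lost (competing enolisation of the aryl ketone with epimerisation of the side‑chain centre), or α‑sulfenylation may occur without elimination. Fallback, soft enolisation followed by palladium‑mediated dehydrosilylation: setting out from 20, TMSOTf/Et3N in CH2Cl2 (−78 to 0 °C) would give the trimethylsilyl enol ether of the ring ketone F5, and stoichiometric Pd(OAc)2 in MeCN/DMSO at rt (Saegusa–Ito oxidation) would return to the route at 23.

**Further compounds**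

F1 | step 12 | (4S,6Z)‑8‑(3,4‑dimethoxyphenyl)‑4‑methoxy‑7‑methyl‑8‑oxo‑6‑(prop‑2‑en‑1‑yl)oct‑6‑enoic acid | COc1ccc(cc1OC)C(=O)/C(C)=C(CC=C)\C[C@@H](OC)CCC(O)=O
F2 | step 12 | Se‑phenyl (4S,6Z)‑8‑(3,4‑dimethoxyphenyl)‑4‑methoxy‑7‑methyl‑8‑oxo‑6‑(prop‑2‑en‑1‑yl)oct‑6‑eneselenoate | COc1ccc(cc1OC)C(=O)/C(C)=C(CC=C)\C[C@@H](OC)CCC(=O)[Se]c1ccccc1
F3 | step 8 | potassium (2Z,5S)‑5‑hydroxy‑2,9‑dimethyl‑3‑(prop‑2‑en‑1‑yl)deca‑2,8‑dienoate | [K+].[O-]C(=O)/C(C)=C(CC=C)\C[C@@H](O)CCC=C(C)C
F4 | step 8 | methyl (2Z,5S)‑5‑methoxy‑2,9‑dimethyl‑3‑(prop‑2‑en‑1‑yl)deca‑2,8‑dienoate | COC(=O)/C(C)=C(CC=C)\C[C@@H](OC)CCC=C(C)C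
F5 | step 13 | trimethylsilyl enol ether of 20 (ring C1–C6 enol ether) | C=CC[C@]1([C@H](C)C(=O)c2ccc(OC)c(OC)c2)C[C@@H](OC)CC=C1O[Si](C)(C)C
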